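**Plan**

1. Retrosynthetic cuts: the C8 ester C–O bond is cut first. The butenolide is then cut at C11–C12, with removal of C12 as CO and of the C13–OAc bond, which leads back to a ten-membered α-allenic alcohol (C6–OH, C7=C11=C13H2). The ring bond C6–C7 is cut next (epoxy aldehyde plus propargylic bromide), then the two epoxides and C1=C2 (Wittig), then C8–C9 (allylation/lactonisation).
2. Enabling feature: in the butenolide ring (O6, C6, C7, C11, C12) the tetrasubstituted C7=C11 bond is exocyclic to the ten-membered ring, and C11 carries both the carbonyl C12 and the oxygenated C13. This array equals an exocyclic allene next to the C6 hydroxyl, plus CO, plus acetate, and the allene has no alkene geometry to control.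
3. Forward order: the chain C13–C11–C7–C8–C9–C10–C1 is built from an ynal and ethyl 2-(bromomethyl)acrylate and joined to a C2–C6 ylide. The 4,5-epoxide and then the 1,2-epoxide follow. The ten-membered ring is closed by chromium-mediated propargylation, the butenolide ring by oxidative carbonylation, and the side-chain ester is attached last.
4. Stereochemistry: C8 comes from a catalytic asymmetric allylation, C4/C5 from Sharpless epoxidation of the E-allylic alcohol, C1/C2 from Shi epoxidation of the Z-diene, and C6 from the ring closure. The key step creates no stereocentre.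

Key step: step 18

Remark: locants C1–C15 are those of the germacrane skeleton of the target and are kept for all intermediates (ring C1–C10, C11 lactone α-carbon, C12 lactone carbonyl, C13 acetoxymethyl carbon, C14 exocyclic methylene on C10, C15 methyl on C4).

**Route**

Step 1
Reactants: 1 but-2-yne-1,4-diol
Product: 2 4-((4-methoxybenzyl)oxy)but-2-yn-1-ol
Conditions: NaH (1 equiv), 4-methoxybenzyl chloride (1 equiv), Bu4NI (cat.), THF/DMF, 0 °C to rt; 1 in threefold excess
Reagents that add atoms: 4-methoxybenzyl chloride, COc1ccc(CCl)cc1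
Why: Williamson etherification, in which the excess of the symmetrical diol should hold the reaction at the mono-ether.

Step 2
Reactants: 2 4-((4-methoxybenzyl)oxy)but-2-yn-1-ol
Product: 3 4-((4-methoxybenzyl)oxy)but-2-ynal
Conditions: MnO2 (activated, excess), CH2Cl2, rt
Reagents that add atoms: none
Why: MnO2 oxidation of an activated propargylic alcohol should stop cleanly at the ynal and leave the benzylic ether alone.

Step 3
Reactants: 3 4-((4-methoxybenzyl)oxy)but-2-ynal; 4 ethyl 2-(bromomethyl)acrylate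
Product: 7 (S)-5-(3-((4-methoxybenzyl)oxy)prop-1-yn-1-yl)-3-methylidenedihydrofuran-2(3H)-one, via silyl ether 5 (not isolated), via hydroxy ester 6 (not isolated)
Conditions: CrCl2 (10 mol %), chiral carbazole-bis(oxazoline) ligand (12 mol %), Mn powder, Me3SiCl, iPr2NEt (cat.), THF, rt; then 1 M HCl, THF, rt
Reagents that add atoms: none
Why: Catalytic enantioselective Nozaki–Hiyama–Kishi 2-(alkoxycarbonyl)allylation (Mn as terminal reductant, Me3SiCl for turnover) followed by acid-mediated desilylation and lactonisation, in which the ligand enantiomer that sends the allyl group to the Si face of the aldehyde sets C8 as S.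

Step 4
Reactants: 7 (S)-5-(3-((4-methoxybenzyl)oxy)prop-1-yn-1-yl)-3-methylidenedihydrofuran-2(3H)-one
Product: 8 (5S)-5-(3-((4-methoxybenzyl)oxy)prop-1-yn-1-yl)-3-methylidenetetrahydrofuran-2-ol (lactol, both anomers)
Conditions: iBu2AlH (1.1 equiv), CH2Cl2, −78 °C
Reagents that add atoms: none
Why: Partial reduction of the lactone at low temperature should stop at the aluminium hemiacetal and give the lactol, a masked 2-substituted acrolein, without touching C8.

Step 5
Reactants: 9 3-methylbut-2-en-1-ol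
Product: 10 tert-butyldimethyl((3-methylbut-2-en-1-yl)oxy)silane
Conditions: tert-butyldimethylsilyl chloride, imidazole, CH2Cl2, rt
Reagents that add atoms: tert-butyldimethylsilyl chloride, CC(C)(C)[Si](C)(C)Cl
Why: Routine silylation of a primary allylic alcohol.

Step 6
Reactants: 10 tert-butyldimethyl((3-methylbut-2-en-1-yl)oxy)silane
Product: 11 (E)-4-((tert-butyldimethylsilyl)oxy)-2-methylbut-2-en-1-ol
Conditions: SeO2 (cat.), t-BuOOH, salicylic acid (cat.), CH2Cl2, rt
Reagents that add atoms: selenium dioxide, O=[Se]=O (catalytic oxygen carrier); tert-butyl hydroperoxide, CC(C)(C)OO (stoichiometric oxygen source)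
Why: Catalytic SeO2 allylic oxidation (ene reaction, then [2,3] shift) should hydroxylate the methyl group trans to the chain and so give the E-allylic alcohol.

Step 7
Reactants: 11 (E)-4-((tert-butyldimethylsilyl)oxy)-2-methylbut-2-en-1-ol
Product: 12 (E)-((4-bromo-3-methylbut-2-en-1-yl)oxy)(tert-butyl)dimethylsilane
Conditions: CBr4, PPh3, CH2Cl2, 0 °C
Reagents that add atoms: carbon tetrabromide, BrC(Br)(Br)Br
Why: Appel bromination of a primary allylic alcohol proceeds by SN2 on the oxyphosphonium ion and should keep the E geometry.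

Step 8
Reactants: 12 (E)-((4-bromo-3-methylbut-2-en-1-yl)oxy)(tert-butyl)dimethylsilane; 13 methyltriphenylphosphonium bromide
Product: 15 (E)-(5-((tert-butyldimethylsilyl)oxy)-3-methylpent-3-en-1-yl)triphenylphosphonium bromide, via methylidenetriphenylphosphorane 14 (not isolated)
Conditions: n-BuLi, THF, −78 to 0 °C; then 12, −78 °C to rt; salt isolated by trituration
Reagents that add atoms: none
Why: C-alkylation of the non-stabilised ylide by the primary allylic bromide (SN2) should give the chain-extended phosphonium salt, with C2 coming from the ylide carbon.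

Step 9
Reactants: 8 (5S)-5-(3-((4-methoxybenzyl)oxy)prop-1-yn-1-yl)-3-methylidenetetrahydrofuran-2-ol; 15 (E)-(5-((tert-butyldimethylsilyl)oxy)-3-methylpent-3-en-1-yl)triphenylphosphonium bromide
Product: 17 (2E,5Z,9S)-1-((tert-butyldimethylsilyl)oxy)-12-((4-methoxybenzyl)oxy)-3-methyl-7-methylidenedodeca-2,5-dien-10-yn-9-ol, via phosphorus ylide 16 (not isolated)
Conditions: 15 (2.2 equiv), KN(SiMe3)2 (2.1 equiv), THF, −78 °C; then 8, −78 °C to rt
Reagents that add atoms: none
Why: Wittig olefination of the lactol through its ring-opened hydroxy enal, in which the salt-free non-stabilised ylide should give the Z-C1=C2 bond under kinetic control while the first equivalent of ylide serves as base for the lactol hydroxyl.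

Step 10
Reactants: 17 (2E,5Z,9S)-1-((tert-butyldimethylsilyl)oxy)-12-((4-methoxybenzyl)oxy)-3-methyl-7-methylidenedodeca-2,5-dien-10-yn-9-ol
Product: 18 (2E,5Z,9S)-1,9-bis((tert-butyldimethylsilyl)oxy)-12-((4-methoxybenzyl)oxy)-3-methyl-7-methylidenedodeca-2,5-dien-10-yne
Conditions: tert-butyldimethylsilyl chloride, imidazole, DMF, rt
Reagents that add atoms: tert-butyldimethylsilyl chloride, CC(C)(C)[Si](C)(C)Cl
Why: Silylation of the secondary propargylic C8 hydroxyl, which must stay masked until the butenolide has been closed towards O6.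

Step 11
Reactants: 18 (2E,5Z,9S)-1,9-bis((tert-butyldimethylsilyl)oxy)-12-((4-methoxybenzyl)oxy)-3-methyl-7-methylidenedodeca-2,5-dien-10-yne
Product: 19 (2E,5Z,9S)-9-((tert-butyldimethylsilyl)oxy)-12-((4-methoxybenzyl)oxy)-3-methyl-7-methylidenedodeca-2,5-dien-10-yn-1-ol
Conditions: camphorsulfonic acid (cat.), MeOH/CH2Cl2, 0 °C
Reagents that add atoms: none
Why: Acid-catalysed methanolysis should cleave the unhindered primary allylic silyl ether much faster than the secondary one.

Step 12
Reactants: 19 (2E,5Z,9S)-9-((tert-butyldimethylsilyl)oxy)-12-((4-methoxybenzyl)oxy)-3-methyl-7-methylidenedodeca-2,5-dien-10-yn-1-ol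
Product: 20 ((2R,3R)-3-((2Z,6S)-6-((tert-butyldimethylsilyl)oxy)-9-((4-methoxybenzyl)oxy)-4-methylidenenon-2-en-7-yn-1-yl)-3-methyloxiran-2-yl)methanol
Conditions: Ti(OiPr)4 (cat.), D-(−)-diethyl tartrate, t-BuOOH, 4 Å molecular sieves, CH2Cl2, −20 °C
Reagents that add atoms: tert-butyl hydroperoxide, CC(C)(C)OO
Why: Sharpless asymmetric epoxidation reacts only at the allylic alcohol alkene, and D-(−)-tartrate should give the (4R,5R)-epoxide, the same sense in which geraniol gives its (2R,3R)-epoxide.

Step 13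
Reactants: 20 ((2R,3R)-3-((2Z,6S)-6-((tert-butyldimethylsilyl)oxy)-9-((4-methoxybenzyl)oxy)-4-methylidenenon-2-en-7-yn-1-yl)-3-methyloxiran-2-yl)methanol
Product: 21 ((2R,3R)-3-(((2S,3R)-3-((4S)-4-((tert-butyldimethylsilyl)oxy)-7-((4-methoxybenzyl)oxy)hept-1-en-5-yn-2-yl)oxiran-2-yl)methyl)-3-methyloxiran-2-yl)methanol
Conditions: D-glucose-derived N-aryl oxazolidinone ketone (cis-olefin Shi catalyst, 25 mol %), KHSO5 (Oxone), K2CO3–AcOH buffer (pH 8), dimethoxyethane/dimethoxymethane, −10 °C
Reagents that add atoms: potassium peroxymonosulfate (KHSO5), [K+].[O-]S(=O)(=O)OO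
Why: Shi epoxidation adds the dioxirane oxygen stereospecifically to the Z-C1=C2 bond of the conjugated diene, whose vinyl group (C10=C14) sits next to the oxazolidinone in the spiro transition state, which should give the cis-(1R,2S)-epoxide by analogy with cis-β-methylstyrene while the 1,1-disubstituted alkene and the alkyne react far more slowly.

Step 14
Reactants: 21 ((2R,3R)-3-(((2S,3R)-3-((4S)-4-((tert-butyldimethylsilyl)oxy)-7-((4-methoxybenzyl)oxy)hept-1-en-5-yn-2-yl)oxiran-2-yl)methyl)-3-methyloxiran-2-yl)methanol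
Product: 22 (2S,3R)-3-(((2S,3R)-3-((4S)-4-((tert-butyldimethylsilyl)oxy)-7-((4-methoxybenzyl)oxy)hept-1-en-5-yn-2-yl)oxiran-2-yl)methyl)-3-methyloxirane-2-carbaldehyde
Conditions: Dess–Martin periodinane, CH2Cl2, 0 °C to rt
Reagents that add atoms: none
Why: Dess–Martin oxidation of the epoxy alcohol should give the non-enolisable α,β-epoxy aldehyde under near-neutral conditions (the C5 descriptor changes by priority only).

Step 15
Reactants: 22 (2S,3R)-3-(((2S,3R)-3-((4S)-4-((tert-butyldimethylsilyl)oxy)-7-((4-methoxybenzyl)oxy)hept-1-en-5-yn-2-yl)oxiran-2-yl)methyl)-3-methyloxirane-2-carbaldehyde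
Product: 23 (2S,3R)-3-(((2S,3R)-3-((4S)-4-((tert-butyldimethylsilyl)oxy)-7-hydroxyhept-1-en-5-yn-2-yl)oxiran-2-yl)methyl)-3-methyloxirane-2-carbaldehyde
Conditions: DDQ, CH2Cl2/pH 7 buffer, 0 °C
Reagents that add atoms: none
Why: Oxidative cleavage of the 4-methoxybenzyl ether by DDQ is neutral and should spare the epoxides, the aldehyde and the silyl ether, now that no conjugated diene remains.

Step 16
Reactants: 23 (2S,3R)-3-(((2S,3R)-3-((4S)-4-((tert-butyldimethylsilyl)oxy)-7-hydroxyhept-1-en-5-yn-2-yl)oxiran-2-yl)methyl)-3-methyloxirane-2-carbaldehyde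
Product: 25 (2S,3R)-3-(((2S,3R)-3-((4S)-7-bromo-4-((tert-butyldimethylsilyl)oxy)hept-1-en-5-yn-2-yl)oxiran-2-yl)methyl)-3-methyloxirane-2-carbaldehyde, via mesylate 24 (not isolated)
Conditions: MsCl, Et3N, THF, −20 °C; then LiBr, 0 °C
Reagents that add atoms: lithium bromide (LiBr), [Li+].[Br-]
Why: Mesylation and SN2 displacement by bromide convert the primary propargylic alcohol into the bromide at low temperature, where the epoxides and the epoxy aldehyde should persist.

Step 17
Reactants: 25 (2S,3R)-3-(((2S,3R)-3-((4S)-7-bromo-4-((tert-butyldimethylsilyl)oxy)hept-1-en-5-yn-2-yl)oxiran-2-yl)methyl)-3-methyloxirane-2-carbaldehyde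
Product: 26 (1R,2S,4R,5R,6S,8S)-8-((tert-butyldimethylsilyl)oxy)-1,2:4,5-diepoxy-7-ethenylidene-4-methyl-10-methylidenecyclodecan-6-ol (ten-membered α-allenic alcohol, germacrane locants)
Conditions: CrCl2 (8 equiv), THF/DMF, rt, slow addition of 25 to high dilution
Reagents that add atoms: none
Why: Chromium-mediated Barbier (Nozaki–Hiyama-type) propargylation, in which divalent chromium turns the γ-substituted propargylic bromide into a propargyl-chromium species at unhindered C13 that attacks the aldehyde through C7 (SE2') to close the ten-membered ring as the α-allenic alcohol, and the compact cyclic transition state with chromium bridging the aldehyde and C5 epoxide oxygens should give the 5,6-syn (6S) carbinol as in related closures of ten-membered rings onto α,β-epoxy aldehydes.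

Step 18
Reactants: 26 (1R,2S,4R,5R,6S,8S)-8-((tert-butyldimethylsilyl)oxy)-1,2:4,5-diepoxy-7-ethenylidene-4-methyl-10-methylidenecyclodecan-6-ol
Product: 27 (1R,2S,4R,5R,6S,8S)-13-acetoxy-8-((tert-butyldimethylsilyl)oxy)-1,2:4,5-diepoxygermacra-7(11),10(14)-dien-12,6-olide
Conditions: Pd(OAc)2 (10 mol %), p-benzoquinone (2 equiv), AcOH (5 equiv), LiOAc (2 equiv), CO (1 atm), MeCN/THF, 4 Å molecular sieves, rt
Reagents that add atoms: carbon monoxide, [C-]#[O+]; acetic acid, CC(=O)O
Why: Proposed new method: on divalent palladium the C6 hydroxyl and CO should give an alkoxycarbonyl–palladium species (O6–C12(=O)–Pd), whose Pd–C12 bond then adds syn across the distal C11=C13 bond of the allene with C12 going to the central carbon C11; this forms the C11–C12 bond, closes the lactone and leaves a π-allyl palladium unit over C7–C11–C13 that acetate opens at C13, and the zerovalent palladium set free is reoxidised by benzoquinone. The closest known reaction types are the palladium-catalysed cyclocarbonylation of alkynols by intramolecular insertion into an alkoxycarbonyl–palladium bond and the palladium/benzoquinone 1,2-oxidation of allenes, in which acetate opens a π-allyl complex that bears the first-added group on its central carbon. The lactone ring (O6, C6, C7, C11, C12) closes in a 5-exo mode with respect to the C11=C13 bond, bond formation at the central allene carbon being the rule for carbopalladation of allenes. No stereocentre is formed, and the geometry of the tetrasubstituted C7=C11 bond cannot go wrong because C12 is already bound to O6 when the C–C bond forms. The step needs carbonylation of the Pd–alkoxide to outrun 5-endo oxypalladation (O6 to C13) and acetate to enter at C13 and not at C7: CO pressure and acetate base favour the first, the fully substituted C7 and conjugation in the product favour the second, and the silyl ether on O8 keeps the second allylic oxygen from lactonising.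

Step 19
Reactants: 27 (1R,2S,4R,5R,6S,8S)-13-acetoxy-8-((tert-butyldimethylsilyl)oxy)-1,2:4,5-diepoxygermacra-7(11),10(14)-dien-12,6-olide
Product: 28 (1R,2S,4R,5R,6S,8S)-13-acetoxy-1,2:4,5-diepoxy-8-hydroxygermacra-7(11),10(14)-dien-12,6-olide
Conditions: HF·pyridine, excess pyridine, THF, 0 °C to rt
Reagents that add atoms: none
Why: Buffered fluoride should cleave the secondary silyl ether while the excess pyridine keeps the medium too weakly acidic to open the epoxides or move the acetate.

Step 20
Reactants: 29 ethyl 2-(hydroxymethyl)acrylate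
Product: 30 ethyl 2-(((tert-butyldimethylsilyl)oxy)methyl)acrylate
Conditions: tert-butyldimethylsilyl chloride, imidazole, CH2Cl2, rt
Reagents that add atoms: tert-butyldimethylsilyl chloride, CC(C)(C)[Si](C)(C)Cl
Why: Routine silylation masks the side-chain hydroxyl so that it cannot compete in the esterification.

Step 21
Reactants: 30 ethyl 2-(((tert-butyldimethylsilyl)oxy)methyl)acrylate
Product: 32 2-(((tert-butyldimethylsilyl)oxy)methyl)acrylic acid, via lithium carboxylate 31 (not isolated)
Conditions: LiOH, THF/H2O, 0 °C; then 1 M HCl to pH 4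
Reagents that add atoms: lithium hydroxide (LiOH), [Li+].[OH-]
Why: Saponification of the ethyl ester at 0 °C followed by careful acidification should give the acid with the silyl ether intact.

Step 22
Reactants: 28 (1R,2S,4R,5R,6S,8S)-13-acetoxy-1,2:4,5-diepoxy-8-hydroxygermacra-7(11),10(14)-dien-12,6-olide; 32 2-(((tert-butyldimethylsilyl)oxy)methyl)acrylic acid
Product: 33 (1R,2S,4R,5R,6S,8S)-13-acetoxy-8-((2-(((tert-butyldimethylsilyl)oxy)methyl)acryloyl)oxy)-1,2:4,5-diepoxygermacra-7(11),10(14)-dien-12,6-olide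
Conditions: dicyclohexylcarbodiimide, DMAP (cat.), CH2Cl2, 0 °C to rt
Reagents that add atoms: none
Why: Steglich esterification acylates the C8 hydroxyl with retention, since the C8–O bond is not broken, under conditions mild enough for the butenolide and the allylic acetate.

Step 23
Reactants: 33 (1R,2S,4R,5R,6S,8S)-13-acetoxy-8-((2-(((tert-butyldimethylsilyl)oxy)methyl)acryloyl)oxy)-1,2:4,5-diepoxygermacra-7(11),10(14)-dien-12,6-olide
Product: 34 (1R,2S,4R,5R,6S,8S)-13-acetoxy-1,2:4,5-diepoxy-8-((2-(hydroxymethyl)acryloyl)oxy)germacra-7(11),10(14)-dien-12,6-olide (CNP0233746.1)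
Conditions: HF·pyridine, excess pyridine, THF, 0 °C
Reagents that add atoms: none
Why: Buffered fluoride should remove the primary silyl ether quickly and without base, which avoids acyl migration and conjugate addition to the acrylate.

**Compound list**

1 | but-2-yne-1,4-diol | OCC#CCO | starting material
2 | 4-((4-methoxybenzyl)oxy)but-2-yn-1-ol | COc1ccc(COCC#CCO)cc1 | intermediate
3 | 4-((4-methoxybenzyl)oxy)but-2-ynal | COc1ccc(COCC#CC=O)cc1 | intermediate
4 | ethyl 2-(bromomethyl)acrylate | C=C(CBr)C(=O)OCC | starting material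
5 | ethyl (S)-7-((4-methoxybenzyl)oxy)-2-methylidene-4-((trimethylsilyl)oxy)hept-5-ynoate (silyl ether, not isolated) | CCOC(=O)C(=C)C[C@H](O[Si](C)(C)C)C#CCOCc1ccc(OC)cc1 | intermediate
6 | ethyl (S)-4-hydroxy-7-((4-methoxybenzyl)oxy)-2-methylidenehept-5-ynoate (hydroxy ester, not isolated) | CCOC(=O)C(=C)C[C@H](O)C#CCOCc1ccc(OC)cc1 | intermediate
7 | (S)-5-(3-((4-methoxybenzyl)oxy)prop-1-yn-1-yl)-3-methylidenedihydrofuran-2(3H)-one | C=C1C[C@@H](C#CCOCc2ccc(OC)cc2)OC1=O | intermediate
8 | (5S)-5-(3-((4-methoxybenzyl)oxy)prop-1-yn-1-yl)-3-methylidenetetrahydrofuran-2-ol (lactol, both anomers) | C=C1C[C@@H](C#CCOCc2ccc(OC)cc2)OC1O | intermediate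
9 | 3-methylbut-2-en-1-ol | CC(C)=CCO | starting material
10 | tert-butyldimethyl((3-methylbut-2-en-1-yl)oxy)silane | CC(C)=CCO[Si](C)(C)C(C)(C)C | intermediate
11 | (E)-4-((tert-butyldimethylsilyl)oxy)-2-methylbut-2-en-1-ol | OC/C(C)=C/CO[Si](C)(C)C(C)(C)C | intermediate
12 | (E)-((4-bromo-3-methylbut-2-en-1-yl)oxy)(tert-butyl)dimethylsilane | BrC/C(C)=C/CO[Si](C)(C)C(C)(C)C | intermediate
13 | methyltriphenylphosphonium bromide | [Br-].C[P+](c1ccccc1)(c1ccccc1)c1ccccc1 | starting material
14 | methylidenetriphenylphosphorane (not isolated) | C=P(c1ccccc1)(c1ccccc1)c1ccccc1 | intermediate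
15 | (E)-(5-((tert-butyldimethylsilyl)oxy)-3-methylpent-3-en-1-yl)triphenylphosphonium bromide | [Br-].CC(C)(C)[Si](C)(C)OC/C=C(C)/CC[P+](c1ccccc1)(c1ccccc1)c1ccccc1 | intermediate
16 | (E)-(5-((tert-butyldimethylsilyl)oxy)-3-methylpent-3-en-1-ylidene)triphenylphosphorane (not isolated) | CC(C)(C)[Si](C)(C)OC/C=C(C)/CC=P(c1ccccc1)(c1ccccc1)c1ccccc1 | intermediate
17 | (2E,5Z,9S)-1-((tert-butyldimethylsilyl)oxy)-12-((4-methoxybenzyl)oxy)-3-methyl-7-methylidenedodeca-2,5-dien-10-yn-9-ol | COc1ccc(COCC#C[C@@H](O)CC(=C)/C=C\C/C(C)=C/CO[Si](C)(C)C(C)(C)C)cc1 | intermediate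
18 | (2E,5Z,9S)-1,9-bis((tert-butyldimethylsilyl)oxy)-12-((4-methoxybenzyl)oxy)-3-methyl-7-methylidenedodeca-2,5-dien-10-yne | COc1ccc(COCC#C[C@@H](O[Si](C)(C)C(C)(C)C)CC(=C)/C=C\C/C(C)=C/CO[Si](C)(C)C(C)(C)C)cc1 | intermediate
19 | (2E,5Z,9S)-9-((tert-butyldimethylsilyl)oxy)-12-((4-methoxybenzyl)oxy)-3-methyl-7-methylidenedodeca-2,5-dien-10-yn-1-ol | COc1ccc(COCC#C[C@@H](O[Si](C)(C)C(C)(C)C)CC(=C)/C=C\C/C(C)=C/CO)cc1 | intermediate
20 | ((2R,3R)-3-((2Z,6S)-6-((tert-butyldimethylsilyl)oxy)-9-((4-methoxybenzyl)oxy)-4-methylidenenon-2-en-7-yn-1-yl)-3-methyloxiran-2-yl)methanol | COc1ccc(COCC#C[C@@H](O[Si](C)(C)C(C)(C)C)CC(=C)/C=C\C[C@@]2(C)O[C@@H]2CO)cc1 | intermediate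
21 | ((2R,3R)-3-(((2S,3R)-3-((4S)-4-((tert-butyldimethylsilyl)oxy)-7-((4-methoxybenzyl)oxy)hept-1-en-5-yn-2-yl)oxiran-2-yl)methyl)-3-methyloxiran-2-yl)methanol | COc1ccc(COCC#C[C@@H](O[Si](C)(C)C(C)(C)C)CC(=C)[C@H]2O[C@H]2C[C@@]2(C)O[C@@H]2CO)cc1 | intermediate
22 | (2S,3R)-3-(((2S,3R)-3-((4S)-4-((tert-butyldimethylsilyl)oxy)-7-((4-methoxybenzyl)oxy)hept-1-en-5-yn-2-yl)oxiran-2-yl)methyl)-3-methyloxirane-2-carbaldehyde | COc1ccc(COCC#C[C@@H](O[Si](C)(C)C(C)(C)C)CC(=C)[C@H]2O[C@H]2C[C@@]2(C)O[C@@H]2C=O)cc1 | intermediate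
23 | (2S,3R)-3-(((2S,3R)-3-((4S)-4-((tert-butyldimethylsilyl)oxy)-7-hydroxyhept-1-en-5-yn-2-yl)oxiran-2-yl)methyl)-3-methyloxirane-2-carbaldehyde | OCC#C[C@@H](O[Si](C)(C)C(C)(C)C)CC(=C)[C@H]1O[C@H]1C[C@@]1(C)O[C@@H]1C=O | intermediate
24 | methanesulfonate of the C13 hydroxyl of 23 (not isolated) | CS(=O)(=O)OCC#C[C@@H](O[Si](C)(C)C(C)(C)C)CC(=C)[C@H]1O[C@H]1C[C@@]1(C)O[C@@H]1C=O | intermediate
25 | (2S,3R)-3-(((2S,3R)-3-((4S)-7-bromo-4-((tert-butyldimethylsilyl)oxy)hept-1-en-5-yn-2-yl)oxiran-2-yl)methyl)-3-methyloxirane-2-carbaldehyde | BrCC#C[C@@H](O[Si](C)(C)C(C)(C)C)CC(=C)[C@H]1O[C@H]1C[C@@]1(C)O[C@@H]1C=O | intermediate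
26 | (1R,2S,4R,5R,6S,8S)-8-((tert-butyldimethylsilyl)oxy)-1,2:4,5-diepoxy-7-ethenylidene-4-methyl-10-methylidenecyclodecan-6-ol (germacrane locants) | CC(C)(C)[Si](C)(C)O[C@H]1CC(=C)[C@H]2O[C@H]2C[C@@]2(C)O[C@@H]2[C@@H](O)C1=C=C | intermediate
27 | (1R,2S,4R,5R,6S,8S)-13-acetoxy-8-((tert-butyldimethylsilyl)oxy)-1,2:4,5-diepoxygermacra-7(11),10(14)-dien-12,6-olide | CC(C)(C)[Si](C)(C)O[C@H]1CC(=C)[C@H]2O[C@H]2C[C@@]2(C)O[C@@H]2[C@H]2OC(=O)C(COC(C)=O)=C12 | intermediate
28 | (1R,2S,4R,5R,6S,8S)-13-acetoxy-1,2:4,5-diepoxy-8-hydroxygermacra-7(11),10(14)-dien-12,6-olide | O[C@H]1CC(=C)[C@H]2O[C@H]2C[C@@]2(C)O[C@@H]2[C@H]2OC(=O)C(COC(C)=O)=C12 | intermediate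
29 | ethyl 2-(hydroxymethyl)acrylate | C=C(CO)C(=O)OCC | starting material
30 | ethyl 2-(((tert-butyldimethylsilyl)oxy)methyl)acrylate | C=C(CO[Si](C)(C)C(C)(C)C)C(=O)OCC | intermediate
31 | lithium 2-(((tert-butyldimethylsilyl)oxy)methyl)acrylate (not isolated) | [Li+].C=C(CO[Si](C)(C)C(C)(C)C)C(=O)[O-] | intermediate
32 | 2-(((tert-butyldimethylsilyl)oxy)methyl)acrylic acid | C=C(CO[Si](C)(C)C(C)(C)C)C(=O)O | intermediate
33 | (1R,2S,4R,5R,6S,8S)-13-acetoxy-8-((2-(((tert-butyldimethylsilyl)oxy)methyl)acryloyl)oxy)-1,2:4,5-diepoxygermacra-7(11),10(14)-dien-12,6-olide | C=C(CO[Si](C)(C)C(C)(C)C)C(=O)O[C@H]1CC(=C)[C@H]2O[C@H]2C[C@@]2(C)O[C@@H]2[C@H]2OC(=O)C(COC(C)=O)=C12 | intermediate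
34 | (1R,2S,4R,5R,6S,8S)-13-acetoxy-1,2:4,5-diepoxy-8-((2-(hydroxymethyl)acryloyl)oxy)germacra-7(11),10(14)-dien-12,6-olide (CNP0233746.1) | C=C(CO)C(=O)O[C@H]1CC(=C)[C@H]2O[C@H]2C[C@@]2(C)O[C@@H]2[C@H]2OC(=O)C(COC(C)=O)=C12 | target

**Step count and risks**

Total steps: 23. Longest linear sequence: 17 (steps 1–4, 9–19, 22, 23).

Step 18 (proposed new method). What may go wrong:
- 5-endo oxypalladation of the allenol by divalent palladium before CO is taken up, which would give a 2,5-dihydrofuran;
- ionisation of the vinyl epoxide by transient zerovalent palladium;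
- entry of acetate at C7.

The fallback uses known reactions, sets out from 26 and comes back at 27. Iodoetherification of 26 with N-iodosuccinimide (CH2Cl2, 0 °C) should close the 5-endo ring from O6 to the allene terminus and give the 11-iodo-2,5-dihydrofuran F1. Allylic oxidation of its unhindered ring CH2 with CrO3·3,5-dimethylpyrazole should give the α-iodobutenolide F2, in which the former allene terminus is the lactone carbonyl. Stille coupling with (tributylstannyl)methanol (Pd2(dba)3, AsPh3, CuI) should give the α-hydroxymethyl butenolide F3, and acetylation (Ac2O, pyridine) gives 27. The ring fixes the alkene geometry here as well; the short exposure of the vinyl epoxide to zerovalent palladium in the Stille step is the weak point of this path.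

Step 17. What may go wrong:
- attack on the wrong face of the aldehyde, because the open-chain dipole-controlled preference of an α,β-epoxy aldehyde opposes the required 5,6-syn relationship;
- a competing twelve-membered homopropargylic closure.

The fallback sets C6 by reagent-controlled ketone reduction instead of by the ring closure; it sets out from 25 and comes back at 26. The same chromium-mediated closure is accepted whatever its C6 outcome and gives the C6-epimeric allenol F4. Dess–Martin oxidation gives the allenyl ketone F5. Corey–Bakshi–Shibata reduction with (S)-Me-CBS and catecholborane at −78 °C should then deliver hydride to the Re face (allenyl carbon as the large group) and give the (6S)-alcohol 26.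

Step 9. What may go wrong:
- oxa-Michael cyclisation of the ring-opened lactol alkoxide onto its own 2-substituted acrolein;
- erosion of Z-selectivity by the alkoxide.

The fallback silylates O8 before the enal is unveiled; it sets out from 7 and comes back at 18, so step 10 is no longer needed. Opening of lactone 7 with Me(MeO)NH·HCl/Me3Al gives the hydroxy Weinreb amide F6. Silylation (tert-butyldimethylsilyl chloride, imidazole) gives F7. Reduction with iBu2AlH at −78 °C gives the enal F8, and Wittig reaction of F8 with ylide 16 (from 15 and KN(SiMe3)2) should give 18 directly.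

Further compounds
F1 | step 18 | (1R,2S,4R,5R,6S,8S)-8-((tert-butyldimethylsilyl)oxy)-1,2:4,5-diepoxy-11-iodo-6,13-epoxygermacra-7(11),10(14)-diene (3-iodo-2,5-dihydrofuran) | CC(C)(C)[Si](C)(C)O[C@H]1CC(=C)[C@H]2O[C@H]2C[C@@]2(C)O[C@@H]2[C@H]2OCC(I)=C12
F2 | step 18 | α-iodobutenolide: lactone 27 with iodine on C11 in place of the acetoxymethyl group | CC(C)(C)[Si](C)(C)O[C@H]1CC(=C)[C@H]2O[C@H]2C[C@@]2(C)O[C@@H]2[C@H]2OC(=O)C(I)=C12
F3 | step 18 | α-hydroxymethyl butenolide: 27 with free CH2OH in place of CH2OAc | CC(C)(C)[Si](C)(C)O[C@H]1CC(=C)[C@H]2O[C@H]2C[C@@]2(C)O[C@@H]2[C@H]2OC(=O)C(CO)=C12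
F4 | step 17 | (6R)-epimer of allenol 26 | CC(C)(C)[Si](C)(C)O[C@H]1CC(=C)[C@H]2O[C@H]2C[C@@]2(C)O[C@@H]2[C@H](O)C1=C=C
F5 | step 17 | allenyl ketone: 26 with C6 as ketone | CC(C)(C)[Si](C)(C)O[C@H]1CC(=C)[C@H]2O[C@H]2C[C@@]2(C)O[C@@H]2C(=O)C1=C=C
F6 | step 9 | (S)-4-hydroxy-N-methoxy-7-((4-methoxybenzyl)oxy)-N-methyl-2-methylidenehept-5-ynamide | CON(C)C(=O)C(=C)C[C@H](O)C#CCOCc1ccc(OC)cc1
F7 | step 9 | (S)-4-((tert-butyldimethylsilyl)oxy)-N-methoxy-7-((4-methoxybenzyl)oxy)-N-methyl-2-methylidenehept-5-ynamide | CON(C)C(=O)C(=C)C[C@H](O[Si](C)(C)C(C)(C)C)C#CCOCc1ccc(OC)cc1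
F8 | step 9 | (S)-4-((tert-butyldimethylsilyl)oxy)-7-((4-methoxybenzyl)oxy)-2-methylidenehept-5-ynal | O=CC(=C)C[C@H](O[Si](C)(C)C(C)(C)C)C#CCOCc1ccc(OC)cc1
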